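- I began with the amounts: more reagent was charged than substrate, 3.00 times as much, so substrate was the limiting reagent and I counted everything as a fraction of its charge. On free catalyst, substrate and reagent go reversibly to product; meanwhile two free catalyst destroy each other as spent catalyst, and added ligand parks free catalyst as idle complex.

in all of them: substrate 0.12 M; reagent 0.360 M; free catalyst 12 mM; added ligand 6.3 mM; time 3.0 min
- alder: temperature 40 °C
- cedar: temperature 55 °C
- birch: at 40 °C until 1.5 min, from then on at 70 °C
- oak: temperature 70 °C

- which flask leads in amount of product, in percent of the substrate charged ("all alike" within 1.5 percentage points) (alder / cedar / birch / oak / all alike)
- how much product is there at the end, in percent of the substrate charged: alder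
- how much product is there at the end, in percent of the substrate charged: cedar
- how much product is there at the end, in percent of the substrate charged: birch
- how much product is there at the end, in percent of the substrate charged: oak

- where a step has two of a species, its rate is k times that concentration squared, and two are used at each turn
- constants are those at 40 °C; use the activation energies and enthalpies for any other temperature

    substrate + reagent + free catalyst ⇌ product + free catalyst, rate k1*[substrate]*[reagent]*[free catalyst] forward; the back reaction follows from the equilibrium constant (K1 = 1.54 /M, k1 = 3.00 /M²/s, Ea1 = 42.0 kJ/mol, ΔH1 = 37.0 kJ/mol)
    2 free catalyst → spent catalyst (k2 = 0.501 /M/s, Ea2 = 37.0 kJ/mol)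
    free catalyst + added ligand ⇌ idle complex, settled at all times (K3 = 41 /M, ΔH3 = 11.0 kJ/mol)
    (constants at 40 °C)

- I asked first which given number had to be known well. The equilibrium constant did: free catalyst speeds both directions, so it drops out of the balance. I named the fraction of substrate charge turned when forward and back rates are equal the ceiling, and it came to 33.0% for alder.
- Had that constant been twice as large, the ceiling for alder would have been 48.2%, so an error there passes straight into the answer.
- The enthalpy mattered too: the constant was larger in oak, at 5.33 /M, than the 1.54 /M of alder, and that lifted oak's ceiling to 60.5%.
- For the rate constants I compared two times. In alder, the starting forward speed had to cover just the ceiling, which gave a half-way time of about 0.294 min, while free catalyst had a first half-life, by its own loss step alone, of 1.39 min. Doubling that half-way time gave 0.588 min, still shorter than the catalyst half-life, and halving the catalyst half-life gave 0.695 min, still longer than the half-way time.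
- In oak the same pair read 0.132 min against 0.400 min, the half-way time again the shorter.
- For added ligand, its constant times its charge was 0.258, below one, so in alder I expected less catalyst as idle complex than free; and since free catalyst drops out of the balance, the ceiling stayed as reckoned.
- So I committed to alder below 33.0%, oak below 60.5%, cedar between them, and birch below oak, since birch had 1.50 min of heat against the 3.0 min of oak, with its catalyst already aged.
- The forecast named oak, with 32.2% for alder, 46.3% for cedar, 57% for birch and 59.7% for oak, on the ground that “the final temperature largely sets the yield”.
- The simulation gave oak in the lead, with 32.0% for alder, 46.1% for cedar, 56.3% for birch and 59.6% for oak.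

- In alder the relaxation half-life of the main reaction, both ways together, read 0.926 min at the end, shorter than the run of 3.0 min, and 91% of that reaction's turnover stood behind it at 1.50 min: this is thermodynamic control, with 97.0% of the ceiling reached. Birch, under oak's ceiling of 60.5% for its last 1.50 min, held 93.1% of it at 3.00 min, oak held 98.5%, and birch read 60.5% at 30.0 min.

The constants used here were drawn at random within sensible limits; no experiment stands behind them.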